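**Retrosynthetic overview**

1. The strategy rests on ring C being a 2-aryloxyphloroglucinol: C C-1 carries the ring B ether oxygen between the oxygenated C C-2 and C C-6, and C C-4, para to it, carries the fourth oxygen (later the ring D ether). That pattern is a 4-aryloxy-3,5-dioxohexanoate joined methyl carbon to carboxyl carbon, so ring C is cut at C C-3–C C-4 back to the lactone-masked triketide 11, a 5-aryloxy-4-methoxy-6-methyl-2-pyrone.
2. Pyrone 11 comes from AB phenol 6, 3-chloropentane-2,4-dione 7 and CO2 (O-alkylation at the central diketone carbon, dianion carboxylation, lactonisation, O-methylation), so the crowded B–O–C ether needs no aryl coupling.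
3. The other three ethers (A–O–B, C–O–D, D–O–E) each come from a phenol and 2-fluoro-3,5-dimethoxybenzaldehyde 2 by SNAr; Dakin oxidation of the formyl group then gives the next phenol, so one building block supplies rings B, D and E.
4. Ring order: rings A and B enter as arenes and are joined first; the pyrone ring is closed in step 6 and refolded into ring C in step 8; rings D and E are then added and the ten methyl ethers cleaved.

Key step: step 8

Remark (locants used): B C-1 bears the oxygen to ring A and B C-2 the oxygen to ring C; C C-1 bears the oxygen to ring B and C C-4 the oxygen to ring D; D C-1 bears the oxygen to ring C and D C-2 the oxygen to ring E; E C-1 bears the oxygen to ring D. The target has no stereocenter.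

**Route**

Step 1
Reactants: 1 3,5-dimethoxybenzaldehyde
Product: 2 2-fluoro-3,5-dimethoxybenzaldehyde
Conditions: Selectfluor (0.9 equiv), MeCN, 0 °C to rt
Reagents that add atoms: Selectfluor, 1-(chloromethyl)-4-fluoro-1,4-diazoniabicyclo[2.2.2]octane bis(tetrafluoroborate), F[N+]12CC[N+](CCl)(CC1)CC2.F[B-](F)(F)F.F[B-](F)(F)F
Why: Electrophilic aromatic fluorination, in which C-2 (ortho to one methoxy group, para to the other) should react in preference to the more crowded C-4 between the two methoxy groups, while a deficit of reagent limits the 2,6-difluoro by-product, which is removed by chromatography.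

Step 2
Reactants: 3 3,5-dimethoxyphenol; 2 2-fluoro-3,5-dimethoxybenzaldehyde
Product: 4 2-(3,5-dimethoxyphenoxy)-3,5-dimethoxybenzaldehyde (AB aldehyde)
Conditions: K2CO3, DMF, 120 °C
Reagents that add atoms: none
Why: SNAr, in which the phenoxide adds to the fluorine-bearing carbon ortho to the formyl group (which stabilises the anionic σ-adduct) and fluoride leaves, giving the A–O–B ether with B C-1 already flanked by a masked oxygen (CHO) and a methoxy group.

Step 3
Reactants: 4 2-(3,5-dimethoxyphenoxy)-3,5-dimethoxybenzaldehyde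
Product: 6 2-(3,5-dimethoxyphenoxy)-3,5-dimethoxyphenol (AB phenol), via aryl formate 5 (not isolated)
Conditions: mCPBA, CH2Cl2, 0 °C to rt; then MeOH, Et3N, rt
Reagents that add atoms: mCPBA (3-chloroperoxybenzoic acid), OOC(=O)c1cccc(Cl)c1
Why: Dakin-type Baeyer–Villiger oxidation, in which the electron-rich aryl group bearing an ortho aryloxy substituent migrates in preference to hydrogen to give formate 5, whose methanolysis frees the B C-2 hydroxyl.

Step 4
Reactants: 6 2-(3,5-dimethoxyphenoxy)-3,5-dimethoxyphenol; 7 3-chloropentane-2,4-dione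
Product: 8 3-[2-(3,5-dimethoxyphenoxy)-3,5-dimethoxyphenoxy]pentane-2,4-dione
Conditions: Cs2CO3, acetone, reflux
Reagents that add atoms: none
Why: Williamson-type SN2 O-alkylation of the phenoxide at the doubly carbonyl-activated secondary chloride, the usual access to 3-aryloxypentane-2,4-diones, which forms the hindered B–O–C bond at an sp3 carbon before ring C exists.

Step 5
Reactants: 8 3-[2-(3,5-dimethoxyphenoxy)-3,5-dimethoxyphenoxy]pentane-2,4-dione
Product: 9 4-[2-(3,5-dimethoxyphenoxy)-3,5-dimethoxyphenoxy]-3,5-dioxohexanoic acid (racemic at C-4, enolisable)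
Conditions: LiN(iPr)2 (2.2 equiv), THF, −78 to 0 °C; excess CO2, −78 °C; cold 1 M HCl
Reagents that add atoms: carbon dioxide, O=C=O
Why: β-Diketone dianion carboxylation, in which the second equivalent of base deprotonates a terminal methyl group after enolate formation at C-3 and this most basic carbon takes up CO2, the β,δ-diketo acid being kept cold and used at once to avoid decarboxylation.

Step 6
Reactants: 9 4-[2-(3,5-dimethoxyphenoxy)-3,5-dimethoxyphenoxy]-3,5-dioxohexanoic acid
Product: 10 5-[2-(3,5-dimethoxyphenoxy)-3,5-dimethoxyphenoxy]-4-hydroxy-6-methyl-2H-pyran-2-one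
Conditions: Ac2O, 0 °C to rt
Reagents that add atoms: none
Why: Enol lactonisation, in which the mixed anhydride of the acid is attacked by the enol oxygen of the C-5 ketone in a six-membered closure, the established cyclisation of 3,5-dioxo acids to 4-hydroxy-6-methyl-2-pyrones.

Step 7
Reactants: 10 5-[2-(3,5-dimethoxyphenoxy)-3,5-dimethoxyphenoxy]-4-hydroxy-6-methyl-2H-pyran-2-one
Product: 11 5-[2-(3,5-dimethoxyphenoxy)-3,5-dimethoxyphenoxy]-4-methoxy-6-methyl-2H-pyran-2-one
Conditions: Me2SO4, K2CO3, acetone, reflux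
Reagents that add atoms: dimethyl sulfate, COS(=O)(=O)OC
Why: O-methylation of the vinylogous acid, which under these conditions should take place on the 4-oxygen of a 4-hydroxy-6-methyl-2-pyrone to give the 4-methoxy-2-pyrone and not the 2-methoxy-4-pyrone, fixing the oxygen that becomes the C C-6 methyl ether.

Step 8
Reactants: 11 5-[2-(3,5-dimethoxyphenoxy)-3,5-dimethoxyphenoxy]-4-methoxy-6-methyl-2H-pyran-2-one
Product: 13 4-[2-(3,5-dimethoxyphenoxy)-3,5-dimethoxyphenoxy]-5-methoxybenzene-1,3-diol (ABC diol), via ketene enolate 12 (not isolated)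
Conditions: LiN(SiMe3)2 (3.5 equiv), THF (high dilution), −78 °C to reflux; then 1 M HCl
Reagents that add atoms: none
Why: LiN(SiMe3)2 should deprotonate only the 6-methyl group of 11, the one C–H acid conjugated to the lactone carbonyl, and on warming the dienolate should expel the ring oxygen as the enolate of the methyl ketone, unmasking the triketide as dienyl ketene enolate 12. The enolate carbon (the former methyl, C C-3) then adds to the ketene carbon (the former lactone carbonyl, C C-4) in a six-membered closure across the cis-locked diene, a 6π-type ring closure of the dienyl ketene that amounts to an intramolecular Claisen C-acylation; tautomerisation of the dione to the bis-phenoxide of ring C makes the sequence irreversible. The closest known reactions are the base-induced ring opening and Claisen recyclisation of 4-methoxy-6-methyl-2-pyrone to 5-methoxyresorcinol and the base-mediated acyl shift of enol esters to 1,3-diketones. No stereocenter is formed. The step needs C- rather than O-acylation and a single direction of folding: O-acylation only regenerates 11 and is reversible, the 4-methoxy group removes the ketone that would offer an aldol mode, the 6-methyl group is the only enolisable carbon, and the Z geometry of the pyrone C-4/C-5 bond holds the two termini together. Excess base keeps the product as its dianion and dilution disfavours attack of the dienolate on unopened pyrone.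

Step 9
Reactants: 13 4-[2-(3,5-dimethoxyphenoxy)-3,5-dimethoxyphenoxy]-5-methoxybenzene-1,3-diol; 2 2-fluoro-3,5-dimethoxybenzaldehyde
Product: 15 2-{4-[2-(3,5-dimethoxyphenoxy)-3,5-dimethoxyphenoxy]-3,5-dimethoxyphenoxy}-3,5-dimethoxybenzaldehyde (ABCD aldehyde), via hydroxy aldehyde 14 (not isolated)
Conditions: Cs2CO3, DMF, 90 °C, 2 (1.0 equiv), argon; then MeI, rt
Reagents that add atoms: iodomethane, CI
Why: SNAr followed by O-methylation, in which the C C-4 phenoxide, flanked only by hydrogens, should add to the crowded fluoroarene 2 much faster than the C C-2 phenoxide beside the ring B ether, and iodomethane then caps that hindered hydroxyl so that a single phenol is present in the later coupling.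

Step 10
Reactants: 15 2-{4-[2-(3,5-dimethoxyphenoxy)-3,5-dimethoxyphenoxy]-3,5-dimethoxyphenoxy}-3,5-dimethoxybenzaldehyde
Product: 17 2-{4-[2-(3,5-dimethoxyphenoxy)-3,5-dimethoxyphenoxy]-3,5-dimethoxyphenoxy}-3,5-dimethoxyphenol (ABCD phenol), via aryl formate 16 (not isolated)
Conditions: mCPBA, CH2Cl2, 0 °C to rt; then MeOH, Et3N, rt
Reagents that add atoms: mCPBA (3-chloroperoxybenzoic acid), OOC(=O)c1cccc(Cl)c1
Why: Dakin-type Baeyer–Villiger oxidation as in step 3, which turns the formyl group on D C-2 into the hydroxyl that will carry ring E.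

Step 11
Reactants: 17 2-{4-[2-(3,5-dimethoxyphenoxy)-3,5-dimethoxyphenoxy]-3,5-dimethoxyphenoxy}-3,5-dimethoxyphenol; 2 2-fluoro-3,5-dimethoxybenzaldehyde
Product: 18 2-(2-{4-[2-(3,5-dimethoxyphenoxy)-3,5-dimethoxyphenoxy]-3,5-dimethoxyphenoxy}-3,5-dimethoxyphenoxy)-3,5-dimethoxybenzaldehyde (ABCDE aldehyde)
Conditions: Cs2CO3, DMSO, 120 °C, argon
Reagents that add atoms: none
Why: SNAr as in step 2, here between a phenoxide with one ortho substituent and a fluoroarene with two, so the well-dissociated caesium phenoxide in DMSO and a higher temperature are used to form the D–O–E ether with E C-1 between a formyl and a methoxy group.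

Step 12
Reactants: 18 2-(2-{4-[2-(3,5-dimethoxyphenoxy)-3,5-dimethoxyphenoxy]-3,5-dimethoxyphenoxy}-3,5-dimethoxyphenoxy)-3,5-dimethoxybenzaldehyde
Product: 20 2-(2-{4-[2-(3,5-dimethoxyphenoxy)-3,5-dimethoxyphenoxy]-3,5-dimethoxyphenoxy}-3,5-dimethoxyphenoxy)-3,5-dimethoxyphenol (ABCDE phenol), via aryl formate 19 (not isolated)
Conditions: mCPBA, CH2Cl2, 0 °C to rt; then MeOH, Et3N, rt
Reagents that add atoms: mCPBA (3-chloroperoxybenzoic acid), OOC(=O)c1cccc(Cl)c1
Why: Dakin-type Baeyer–Villiger oxidation as in step 3, which converts the E C-2 formyl group into a hydroxyl and so completes the 2,4,6-trioxygenated ring E.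

Step 13
Reactants: 20 2-(2-{4-[2-(3,5-dimethoxyphenoxy)-3,5-dimethoxyphenoxy]-3,5-dimethoxyphenoxy}-3,5-dimethoxyphenoxy)-3,5-dimethoxyphenol
Product: 21 2-[2-[4-[2-(3,5-dihydroxyphenoxy)-3,5-dihydroxyphenoxy]-3,5-dihydroxyphenoxy]-3,5-dihydroxyphenoxy]benzene-1,3,5-triol (CNP0018313.0)
Conditions: BBr3 (excess), CH2Cl2, −78 °C to rt; then MeOH, H2O
Reagents that add atoms: none
Why: Lewis acid cleavage of aryl methyl ethers, in which BBr3 coordinates each methoxy oxygen and bromide removes the methyl group as bromomethane, while the four diaryl ether bonds offer no sp3 carbon for bromide and should stay intact, hydrolysis of the aryl borates giving the undecaphenol.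

**Compound list**

1 | 3,5-dimethoxybenzaldehyde | COc1cc(C=O)cc(OC)c1 | starting material
2 | 2-fluoro-3,5-dimethoxybenzaldehyde | COc1cc(C=O)c(F)c(OC)c1 | intermediate
3 | 3,5-dimethoxyphenol | COc1cc(O)cc(OC)c1 | starting material
4 | 2-(3,5-dimethoxyphenoxy)-3,5-dimethoxybenzaldehyde | COc1cc(OC)cc(Oc2c(C=O)cc(OC)cc2OC)c1 | intermediate
5 | 2-(3,5-dimethoxyphenoxy)-3,5-dimethoxyphenyl formate | COc1cc(OC)cc(Oc2c(OC=O)cc(OC)cc2OC)c1 | intermediate
6 | 2-(3,5-dimethoxyphenoxy)-3,5-dimethoxyphenol | COc1cc(OC)cc(Oc2c(O)cc(OC)cc2OC)c1 | intermediate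
7 | 3-chloropentane-2,4-dione | CC(=O)C(Cl)C(C)=O | starting material
8 | 3-[2-(3,5-dimethoxyphenoxy)-3,5-dimethoxyphenoxy]pentane-2,4-dione | CC(=O)C(Oc1cc(OC)cc(OC)c1Oc1cc(OC)cc(OC)c1)C(C)=O | intermediate
9 | 4-[2-(3,5-dimethoxyphenoxy)-3,5-dimethoxyphenoxy]-3,5-dioxohexanoic acid (racemic) | CC(=O)C(Oc1cc(OC)cc(OC)c1Oc1cc(OC)cc(OC)c1)C(=O)CC(O)=O | intermediate
10 | 5-[2-(3,5-dimethoxyphenoxy)-3,5-dimethoxyphenoxy]-4-hydroxy-6-methyl-2H-pyran-2-one | Cc1oc(=O)cc(O)c1Oc1cc(OC)cc(OC)c1Oc1cc(OC)cc(OC)c1 | intermediate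
11 | 5-[2-(3,5-dimethoxyphenoxy)-3,5-dimethoxyphenoxy]-4-methoxy-6-methyl-2H-pyran-2-one | COc1cc(=O)oc(C)c1Oc1cc(OC)cc(OC)c1Oc1cc(OC)cc(OC)c1 | intermediate
12 | lithium (3Z)-3-[2-(3,5-dimethoxyphenoxy)-3,5-dimethoxyphenoxy]-4-methoxy-6-oxohexa-1,3,5-trien-2-olate | [Li+].C=C([O-])/C(Oc1cc(OC)cc(OC)c1Oc1cc(OC)cc(OC)c1)=C(OC)\C=C=O | intermediate
13 | 4-[2-(3,5-dimethoxyphenoxy)-3,5-dimethoxyphenoxy]-5-methoxybenzene-1,3-diol | COc1cc(O)cc(O)c1Oc1cc(OC)cc(OC)c1Oc1cc(OC)cc(OC)c1 | intermediate
14 | 2-{4-[2-(3,5-dimethoxyphenoxy)-3,5-dimethoxyphenoxy]-3-hydroxy-5-methoxyphenoxy}-3,5-dimethoxybenzaldehyde | COc1cc(Oc2c(C=O)cc(OC)cc2OC)cc(O)c1Oc1cc(OC)cc(OC)c1Oc1cc(OC)cc(OC)c1 | intermediate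
15 | 2-{4-[2-(3,5-dimethoxyphenoxy)-3,5-dimethoxyphenoxy]-3,5-dimethoxyphenoxy}-3,5-dimethoxybenzaldehyde | COc1cc(Oc2c(C=O)cc(OC)cc2OC)cc(OC)c1Oc1cc(OC)cc(OC)c1Oc1cc(OC)cc(OC)c1 | intermediate
16 | 2-{4-[2-(3,5-dimethoxyphenoxy)-3,5-dimethoxyphenoxy]-3,5-dimethoxyphenoxy}-3,5-dimethoxyphenyl formate | COc1cc(Oc2c(OC=O)cc(OC)cc2OC)cc(OC)c1Oc1cc(OC)cc(OC)c1Oc1cc(OC)cc(OC)c1 | intermediate
17 | 2-{4-[2-(3,5-dimethoxyphenoxy)-3,5-dimethoxyphenoxy]-3,5-dimethoxyphenoxy}-3,5-dimethoxyphenol | COc1cc(Oc2c(O)cc(OC)cc2OC)cc(OC)c1Oc1cc(OC)cc(OC)c1Oc1cc(OC)cc(OC)c1 | intermediate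
18 | 2-(2-{4-[2-(3,5-dimethoxyphenoxy)-3,5-dimethoxyphenoxy]-3,5-dimethoxyphenoxy}-3,5-dimethoxyphenoxy)-3,5-dimethoxybenzaldehyde | COc1cc(Oc2c(Oc3c(C=O)cc(OC)cc3OC)cc(OC)cc2OC)cc(OC)c1Oc1cc(OC)cc(OC)c1Oc1cc(OC)cc(OC)c1 | intermediate
19 | 2-(2-{4-[2-(3,5-dimethoxyphenoxy)-3,5-dimethoxyphenoxy]-3,5-dimethoxyphenoxy}-3,5-dimethoxyphenoxy)-3,5-dimethoxyphenyl formate | COc1cc(Oc2c(Oc3c(OC=O)cc(OC)cc3OC)cc(OC)cc2OC)cc(OC)c1Oc1cc(OC)cc(OC)c1Oc1cc(OC)cc(OC)c1 | intermediate
20 | 2-(2-{4-[2-(3,5-dimethoxyphenoxy)-3,5-dimethoxyphenoxy]-3,5-dimethoxyphenoxy}-3,5-dimethoxyphenoxy)-3,5-dimethoxyphenol | COc1cc(Oc2c(Oc3c(O)cc(OC)cc3OC)cc(OC)cc2OC)cc(OC)c1Oc1cc(OC)cc(OC)c1Oc1cc(OC)cc(OC)c1 | intermediate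
21 | 2-[2-[4-[2-(3,5-dihydroxyphenoxy)-3,5-dihydroxyphenoxy]-3,5-dihydroxyphenoxy]-3,5-dihydroxyphenoxy]benzene-1,3,5-triol (CNP0018313.0) | Oc1cc(O)cc(Oc2c(O)cc(O)cc2Oc2c(O)cc(Oc3c(O)cc(O)cc3Oc3c(O)cc(O)cc3O)cc2O)c1 | target

**Step count**

Total steps: 13. Longest linear sequence: 13 steps (steps 1 to 13 from 3,5-dimethoxybenzaldehyde 1; building block 2 from step 1 enters again in steps 9 and 11).

**Steps most likely to fail**

Step 8. The dienolate of 11 may not fragment at accessible temperatures, may add to unopened pyrone, or may re-close on oxygen faster than on carbon, so that ring C is not formed. The fallback sets out from phenol 6 and brings ring C in as a preformed arene by known SNAr and Dakin chemistry. SNAr of 6 on purchased 4-fluoro-3,5-dimethoxybenzaldehyde (K2CO3, DMF, 120 °C) should give 4-[2-(3,5-dimethoxyphenoxy)-3,5-dimethoxyphenoxy]-3,5-dimethoxybenzaldehyde F1. Oxidation with mCPBA should pass through 4-[2-(3,5-dimethoxyphenoxy)-3,5-dimethoxyphenoxy]-3,5-dimethoxyphenyl formate F2, and methanolysis (MeOH, Et3N) should give 4-[2-(3,5-dimethoxyphenoxy)-3,5-dimethoxyphenoxy]-3,5-dimethoxyphenol F3. SNAr of F3 on 2 (Cs2CO3, DMF, 90 °C) returns to the route at compound 15.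

Step 9. Site selectivity between the two phenoxides of 13 may be poor, giving arylation at the C C-2 oxygen or double arylation. The fallback sets out from 13 and replaces kinetic selection by a protecting-group sequence. TIPSCl and imidazole (CH2Cl2, 0 °C) should silylate the unhindered C C-4 hydroxyl to give 2-[2-(3,5-dimethoxyphenoxy)-3,5-dimethoxyphenoxy]-3-methoxy-5-[tri(propan-2-yl)silyloxy]phenol F4. Methylation (MeI, K2CO3, acetone) should give {4-[2-(3,5-dimethoxyphenoxy)-3,5-dimethoxyphenoxy]-3,5-dimethoxyphenoxy}tri(propan-2-yl)silane F5. Fluoride-triggered desilylation and SNAr in one operation with 2 (CsF, DMF, 90 °C) returns to the route at compound 15.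

Step 11. Addition of the hindered phenoxide of 17 to the electron-rich fluoroarene may be slow, and the polyoxygenated phenoxide may decompose at the temperature required. The fallback sets out from 17 and forms the same bond by copper catalysis instead of addition–elimination: Ullmann ether coupling with purchased 2-bromo-3,5-dimethoxybenzaldehyde (CuI, N,N-dimethylglycine, Cs2CO3, dioxane, 100 °C), where the ortho formyl group assists the copper insertion. It returns to the route at compound 18 and makes no compound outside the list (F0).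

**Further compounds**

F1 | step 8 | 4-[2-(3,5-dimethoxyphenoxy)-3,5-dimethoxyphenoxy]-3,5-dimethoxybenzaldehyde | COc1cc(C=O)cc(OC)c1Oc1cc(OC)cc(OC)c1Oc1cc(OC)cc(OC)c1
F2 | step 8 | 4-[2-(3,5-dimethoxyphenoxy)-3,5-dimethoxyphenoxy]-3,5-dimethoxyphenyl formate | COc1cc(OC=O)cc(OC)c1Oc1cc(OC)cc(OC)c1Oc1cc(OC)cc(OC)c1
F3 | step 8 | 4-[2-(3,5-dimethoxyphenoxy)-3,5-dimethoxyphenoxy]-3,5-dimethoxyphenol | COc1cc(O)cc(OC)c1Oc1cc(OC)cc(OC)c1Oc1cc(OC)cc(OC)c1
F4 | step 9 | 2-[2-(3,5-dimethoxyphenoxy)-3,5-dimethoxyphenoxy]-3-methoxy-5-[tri(propan-2-yl)silyloxy]phenol | COc1cc(O[Si](C(C)C)(C(C)C)C(C)C)cc(O)c1Oc1cc(OC)cc(OC)c1Oc1cc(OC)cc(OC)c1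
F5 | step 9 | {4-[2-(3,5-dimethoxyphenoxy)-3,5-dimethoxyphenoxy]-3,5-dimethoxyphenoxy}tri(propan-2-yl)silane | COc1cc(O[Si](C(C)C)(C(C)C)C(C)C)cc(OC)c1Oc1cc(OC)cc(OC)c1Oc1cc(OC)cc(OC)c1
F0 | step 11 | none | none
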